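## The problem

Target 26 is a bibenzyl. Ring A (carbons C1' to C6': C1' on the bridge, C3' methoxy, C5' hydroxyl) is joined by a saturated two-carbon bridge (Ca on ring A, Cb on ring B) to ring B, which carries four contiguous substituents: the bridge at B1, 4-hydroxybenzyl groups at B2 and B6, and a hydroxyl at B5. There is no stereocenter, so the difficulty is entirely regiochemical. B1 lies between two benzyl-bearing carbons, so any bond to B1 is made at a di-ortho-substituted site, and the order of the four neighbors on ring B is not one that electrophilic substitution of a phenol would deliver. Of the five phenolic oxygens only the one at C3' is methylated, and it sits on a resorcinol whose two oxygens are equivalent until one is capped; the methyl group therefore has to arrive already in place. The free phenols are oxidation-prone and the two diarylmethane CH2 groups (C7 on B2, C8 on B6) are doubly benzylic and activated by para oxygen. Quinone-type oxidants and strong acids are therefore avoided late, and the phenols travel as benzyl ethers, released at the end by hydrogenolysis, which spares the methyl ether and the diarylmethanes. The enabling feature is ring A itself: a benzene substituted only at C1' (alkyl), C3' (OMe) and C5' (OH) is the expected product when a 3-alkylcyclobut-2-enone (supplying C5', C6', C1', C2' and the phenol oxygen) is heated with methoxyacetylene 20 (supplying C3', C4' and the methoxy group), and the saturated bridge insulates this chemistry from ring B.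

## Retrosynthesis

**26 to 25.** The last cut is of three O–benzyl bonds, leading to tri-O-benzyl ether 25 with only the ring A phenol free. Benzyl is preferred to silyl or acyl protection because it has to survive a Grignard reagent, lithium amide bases, zinc in acetic acid and heating at 80 °C. Its hydrogenolytic removal leaves the C3' methyl ether and both diarylmethanes alone. The forward step only has to cleave three aryl benzyl ethers in a molecule with no other reducible group.

**25 to 17 and 20.** Ring A is opened across C4'–C5' and C2'–C3' (C5'–C6' is re-formed in the forward direction), giving cyclobutenone 17 and methoxyacetylene 20. The neighboring cuts at the bridge bonds would need an already differentiated resorcinol fragment and a coupling next to crowded B1. This cut instead differentiates OH and OMe by origin (hydroxyl from the carbonyl of 17, methoxy from 20) and removes a whole ring. The forward reaction must give one regiochemical outcome, methoxy meta to both hydroxyl and bridge, and must tolerate three benzyl ethers at 80 °C. Precursor 17 may carry no free hydroxyl, since that would trap ketenes 21 and 23.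

**20 to 18.** Methoxyacetylene 20 is volatile and not reliably stocked, so it is traced by double elimination to chloroacetal 18, a bulk chemical. The forward reaction is asked only for elimination and distillation.

**17 to 16 to 15.** The four-membered ring of 17 is cut at its C1–C2 and C3–C4 bonds (cyclobutenone numbering), via dichlorocyclobutenone 16, back to terminal alkyne 15. A halogenated ketene is chosen over a parent ketene equivalent because its cycloaddition to unactivated terminal alkynes is dependable and regioselective (carbonyl carbon to the CH terminus), which puts the ring B chain at C3 of the enone. The precursor is simpler by one ring. The forward steps must leave benzyl ethers intact in the presence of zinc salts.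

**15 to 13 to 10.** Alkyne 15 is traced through silylalkyne 14 to phenol 13 (one O–benzyl bond and one C–Si bond), and 13 to cyclohexenone 10 by removing one unsaturation. Deferring aromatization until after the chain is attached lets ring B be built from a cyclohexane-1,3-dione, whose numbering fixes where each substituent goes. The forward dehydrogenation must avoid oxidants that attack diarylmethanes, which points to enolate selenenylation and syn-elimination via 11 and 12.

**10 to 6 and 7.** The B1–chain bond is cut. Enone 10 arises from vinylogous ester 6 by 1,2-addition of Grignard reagent 8 (from bromide 7) and acid-induced transposition through carbinol 9. This places the four-carbon alkyne chain on the carbon between the two benzyl-bearing carbons, a bond that a cross-coupling would have to make at a di-ortho-substituted arene. The forward reaction must favor addition over enolization at a flanked carbonyl.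

**6 to 4 and 5; 4 to 3; 3 to 1 and 2.** The C8–ring bond is cut by kinetic α'-benzylation of vinylogous ester 4 with bromide 5. Compound 4 is the enol ether of dione 3, and the C7–ring bond of 3 comes from reductive alkylation of dione 1 with aldehyde 2. Reductive alkylation is chosen over direct alkylation of 1 with 5 because it gives C-monoalkylation only. All four starting materials (1, 2, 5, 7) are purchasable.

## Roads not taken

Alternative 1: The cut is at the C7–aryl and C8–aryl bonds of the two diarylmethanes. In the forward key step, 3-bromo-2,4-bis(bromomethyl)phenyl pivalate A2 would couple twice with 4-(benzyloxy)phenylboronic acid A3 under Pd(PPh3)4 (zerovalent palladium) and anhydrous K3PO4. The benzylic C–Br bonds react ahead of the flanked aryl C–Br bond, giving 2,4-bis[4-(benzyloxy)benzyl]-3-bromophenyl pivalate A1, which keeps the B1 bromide for attaching the bridge and ring A.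
- Merits: only aromatic building blocks, both diarylmethanes formed in one operation, high convergence, and probably fewer steps than the eleven proposed here.
- Weak points: A2 has bromine between two methyl-derived carbons and meta to oxygen, a position that electrophilic bromination of a phenol does not reach, so its preparation is not trivial, and the double benzylic bromination invites over-bromination. Chemoselectivity among three C–Br bonds has to hold twice. The remaining aryl bromide of A1 is di-ortho-substituted, so the bridge-forming coupling is made at the most hindered site. Ring A still has to be supplied with its oxygens already differentiated.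
- Comparison: this road is shorter on paper. The chosen plan sets against it that every position on ring B is fixed by the numbering of dione 1, that the B1 bond is made by carbonyl addition and not by coupling at a flanked arene, and that ring A is differentiated by construction.

Alternative 2: The cut is at both bridge bonds, B1–Cb and C1'–Ca, with a vinyl linchpin. In the forward key step, ring B pinacol boronate A5 and vinyllithium A7 would form a boron ate complex. With ring A triflate A6 and Pd(OAc)2 bearing a ferrocenyl bisphosphine, the ring B aryl group migrates from boron to the vinyl α-carbon (B1–Cb) and reductive elimination forms C1'–Ca, giving the racemic Cb-boronate A4.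
- Merits: a three-component union that forms both bridge bonds at once; the most convergent of the four plans.
- Weak points: the product A4 carries a boron group and a stereocenter that the target does not have, so a protodeboronation is added and a chiral ligand is spent on a center that is erased. The migrating aryl group is di-ortho-substituted, which disfavors both ate-complex formation and the 1,2-shift. A7 is a strongly basic organolithium that has to be dosed exactly, since any excess would attack A6. A5 must itself come from the same kind of hindered ring B aryl halide as in alternative 1, so the ring B access problem is inherited, and A6 again presupposes a differentiated resorcinol.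
- Comparison: this road is better in convergence. The chosen plan sets against it that no superfluous functionality is introduced and that no bond is formed by migration of a flanked aryl group.

Alternative 3: The cut is at B2–C7, C7–aryl, B6–C8 and C8–aryl, with carbon monoxide A10 supplying both benzylic carbons. In the forward key step, the 2,6-dibrominated bibenzyl A9, two molecules of A10 and two of boronic acid A3 would undergo double carbonylative coupling under Pd(OAc)2 with di(1-adamantyl)butylphosphine, giving bis-diaryl ketone A8. Deoxygenation of both ketones would have to follow.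
- Merits: the bibenzyl is assembled early by ordinary chemistry, the one-carbon source is cheap, and reduction of the diaryl ketones could in principle be merged with the final debenzylation.
- Weak points: the bromination pattern of A9 (B2 and B6 but not B4, with ring A being the more electron-rich ring) cannot be obtained by direct bromination of the bibenzyl and has to be built in beforehand. Two carbonylations at positions ortho to the bridge compete with direct, carbon-monoxide-free coupling and with mono-conversion. Two carbonyl groups are introduced only to be removed, and partial reduction to benzhydrols is a further risk.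
- Comparison: this road avoids any ring synthesis and may be comparable in length. The chosen plan sets against it that both benzylic carbons enter at the correct oxidation level and that the ring B substitution pattern is never in question.

Key step: step 10

Assumption: methoxyacetylene 20 is prepared immediately before use (step 9) rather than purchased, because it is volatile and not reliably available. The target has no stereocenter; the stereocenters of 6, 9, 10, 11, 12 and 22 are carried as racemic or diastereomeric mixtures and are erased on aromatization.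

## Route

Step 1
Reactants: 1 cyclohexane-1,3-dione; 2 4-(benzyloxy)benzaldehyde
Product: 3 2-[4-(benzyloxy)benzyl]cyclohexane-1,3-dione
Conditions: Hantzsch ester (diethyl 2,6-dimethyl-1,4-dihydropyridine-3,5-dicarboxylate), L-proline (cat.), CH2Cl2, rt
Reagents that add atoms: none
Why: Organocatalytic three-component reductive alkylation: Knoevenagel condensation of the dione with the aldehyde gives an alkylidene dione that the dihydropyridine reduces by conjugate hydride transfer before a second dione can add, so only C-monoalkylation should result.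

Step 2
Reactants: 3 2-[4-(benzyloxy)benzyl]cyclohexane-1,3-dione
Product: 4 2-[4-(benzyloxy)benzyl]-3-(2-methylpropoxy)cyclohex-2-en-1-one
Conditions: i-BuOH, TsOH·H2O (cat.), toluene, reflux, Dean–Stark
Reagents that add atoms: 2-methylpropan-1-ol, CC(C)CO
Why: Acid-catalyzed enol etherification of a 2-substituted cyclohexane-1,3-dione with azeotropic removal of water; the dione is symmetric, so only one vinylogous ester can form, and the aryl benzyl ether is inert to catalytic TsOH.

Step 3
Reactants: 4 2-[4-(benzyloxy)benzyl]-3-(2-methylpropoxy)cyclohex-2-en-1-one; 5 4-(benzyloxy)benzyl bromide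
Product: 6 2,6-bis[4-(benzyloxy)benzyl]-3-(2-methylpropoxy)cyclohex-2-en-1-one (racemic)
Conditions: LiN(iPr)2, THF, −78 °C; then 5, −78 °C to rt
Reagents that add atoms: none
Why: Kinetic α'-alkylation of a vinylogous ester (first half of the Stork–Danheiser sequence): the amide base removes the C6 proton to give the cross-conjugated enolate, which is C-alkylated by the reactive benzylic bromide; the new stereocenter forms as a racemate and is erased in step 5.

Step 4
Reactants: 6 2,6-bis[4-(benzyloxy)benzyl]-3-(2-methylpropoxy)cyclohex-2-en-1-one; 7 (4-bromobut-1-yn-1-yl)trimethylsilane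
Product: 10 2,4-bis[4-(benzyloxy)benzyl]-3-[4-(trimethylsilyl)but-3-yn-1-yl]cyclohex-2-en-1-one (racemic), via silylbutynylmagnesium bromide 8 (not isolated), via tertiary allylic carbinol 9 (not isolated)
Conditions: 7, Mg, THF, rt to 40 °C; then 6, CeCl3 (anhydrous), THF, −78 to 0 °C; then 1 M HCl, THF, rt
Reagents that add atoms: water, O
Why: Stork–Danheiser alkylative carbonyl transposition: 1,2-addition of the homopropargylic Grignard reagent (the CeCl3 additive suppresses enolization at the flanked carbonyl) and acid-induced ionization and hydrolysis of the β-alkoxy allylic carbinol give the transposed enone with the chain on the carbon between the two benzyl-bearing carbons; the silylalkyne is inert to dilute aqueous HCl.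

Step 5
Reactants: 10 2,4-bis[4-(benzyloxy)benzyl]-3-[4-(trimethylsilyl)but-3-yn-1-yl]cyclohex-2-en-1-one
Product: 13 2,4-bis[4-(benzyloxy)benzyl]-3-[4-(trimethylsilyl)but-3-yn-1-yl]phenol, via phenylselanyl enone 11 (not isolated), via cross-conjugated dienone 12 (not isolated)
Conditions: LiN(iPr)2, THF, −78 °C; PhSeCl, −78 °C; then 30% H2O2, pyridine, CH2Cl2, 0 °C to rt
Reagents that add atoms: none
Why: Enone-to-phenol dehydrogenation by kinetic α'-selenenylation and selenoxide syn-elimination: the C6 enolate is trapped by PhSeCl, oxidation at selenium triggers elimination toward C5 below room temperature, and the resulting 4H-cyclohexa-2,5-dienone tautomerizes to the phenol; no oxidant able to attack the diarylmethane positions is used and the C4 stereocenter is erased.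

Step 6
Reactants: 13 2,4-bis[4-(benzyloxy)benzyl]-3-[4-(trimethylsilyl)but-3-yn-1-yl]phenol
Product: 15 1-(benzyloxy)-2,4-bis[4-(benzyloxy)benzyl]-3-(but-3-yn-1-yl)benzene, via silylalkyne benzyl ether 14 (not isolated)
Conditions: BnBr, K2CO3, DMF, rt; then MeOH, rt
Reagents that add atoms: benzyl bromide, BrCc1ccccc1
Why: Williamson O-benzylation of the phenol followed in the same flask by carbonate-catalyzed methanolysis of the alkynyl C–Si bond; the aryl benzyl ethers and diarylmethanes are inert to both operations.

Step 7
Reactants: 15 1-(benzyloxy)-2,4-bis[4-(benzyloxy)benzyl]-3-(but-3-yn-1-yl)benzene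
Product: 16 3-{2-[3-(benzyloxy)-2,6-bis(4-(benzyloxy)benzyl)phenyl]ethyl}-4,4-dichlorocyclobut-2-en-1-one
Conditions: Cl3CCOCl, Zn(Cu), Et2O/DME, rt to reflux
Reagents that add atoms: trichloroacetyl chloride, ClC(=O)C(Cl)(Cl)Cl
Why: [2+2] cycloaddition of dichloroketene, generated by zinc dechlorination of the acid chloride, with a terminal alkyne; the ketene carbonyl carbon bonds to the terminal CH so the chain ends up at C3, and DME ligates the ZnCl2 formed so that the benzyl ethers are not attacked.

Step 8
Reactants: 16 3-{2-[3-(benzyloxy)-2,6-bis(4-(benzyloxy)benzyl)phenyl]ethyl}-4,4-dichlorocyclobut-2-en-1-one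
Product: 17 3-{2-[3-(benzyloxy)-2,6-bis(4-(benzyloxy)benzyl)phenyl]ethyl}cyclobut-2-en-1-one
Conditions: Zn dust, AcOH, TMEDA, EtOH, 0 °C to rt
Reagents that add atoms: none
Why: Reductive dechlorination of an α,α-dichloroketone by zinc in amine-buffered acetic acid, the standard second stage of the dichloroketene route to 3-alkylcyclobutenones; the buffer prevents acid-induced isomerization or opening of the strained enone, and benzyl ethers are untouched.

Step 9
Reactants: 18 2-chloro-1,1-dimethoxyethane
Product: 20 methoxyacetylene, via sodium methoxyacetylide 19 (not isolated)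
Conditions: NaNH2 (3 equiv), liquid NH3, −33 °C; then cold aqueous NaCl; distilled into cold toluene
Reagents that add atoms: none
Why: Base-induced double elimination (loss of methanol, then of HCl) from an α-chloro acetal, the classical preparation of alkoxyacetylenes; the third equivalent of amide holds the product as its sodium acetylide until the aqueous quench, and the low-boiling ynol ether is collected as a toluene solution for immediate use.

Step 10
Reactants: 17 3-{2-[3-(benzyloxy)-2,6-bis(4-(benzyloxy)benzyl)phenyl]ethyl}cyclobut-2-en-1-one; 20 methoxyacetylene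
Product: 25 3-{2-[3-(benzyloxy)-2,6-bis(4-(benzyloxy)benzyl)phenyl]ethyl}-5-methoxyphenol, via vinylketene 21 (not isolated), via alkenylcyclobutenone 22 (not isolated), via dienylketene 23 (not isolated), via cyclohexadienone 24 (not isolated)
Conditions: 20 (3–5 equiv), toluene, 80 °C, sealed tube
Reagents that add atoms: none
Why: Danheiser benzannulation, a cascade of four pericyclic steps in one flask. Thermal four-electron conrotatory opening of 17 gives vinylketene 21, and the electron-rich alkyne 20 adds to it in a [2+2] cycloaddition in which the ketene carbonyl carbon (C5') bonds to the nucleophilic CH terminus (C4') and the ketene α-carbon (C2') to the methoxy-bearing carbon (C3'), giving 22. A second four-electron opening breaks C5'–C2' and gives dienylketene 23; this opening is reversible and only the isomer with ketene and vinyl group cis, as drawn for 23, goes on. Ring A is then closed by a thermal six-electron disrotatory electrocyclization of that triene (C5'–C6', all six ring atoms from the triene) to cyclohexadienone 24, which tautomerizes to phenol 25. The closest known reaction type is the benzannulation of 3-alkylcyclobutenones with alkoxyacetylenes to 5-alkylresorcinol monoethers. No stereocenter is created, the sp3 carbon of 22 being transient. The selectivity needed is regiochemical, methoxy meta to both hydroxyl and bridge, and it is secured by the polarity of the ketene–ynol ether cycloaddition; because the hydroxyl comes from the carbonyl of 17 and the methoxy group from 20, the two ring A oxygens are differentiated by origin. All other hydroxyls are benzylated so that only product 25 can intercept the ketenes, and the excess of 20 keeps that interception slow.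

Step 11
Reactants: 25 3-{2-[3-(benzyloxy)-2,6-bis(4-(benzyloxy)benzyl)phenyl]ethyl}-5-methoxyphenol
Product: 26 2,4-bis(4-hydroxybenzyl)-3-[2-(3-hydroxy-5-methoxyphenyl)ethyl]phenol
Conditions: H2 (1 atm), Pd/C, EtOAc/MeOH, rt
Reagents that add atoms: none
Why: Catalytic hydrogenolysis of three aryl benzyl ethers; the aryl methyl ether, the diarylmethane C–C bonds and the bibenzyl bridge are stable to hydrogen over Pd/C at room temperature, and no stereocenter is involved.

## Compound list

1 | cyclohexane-1,3-dione | O=C1CCCC(=O)C1 | starting material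
2 | 4-(benzyloxy)benzaldehyde | O=Cc1ccc(OCc2ccccc2)cc1 | starting material
3 | 2-[4-(benzyloxy)benzyl]cyclohexane-1,3-dione | O=C1CCCC(=O)C1Cc1ccc(OCc2ccccc2)cc1 | intermediate
4 | 2-[4-(benzyloxy)benzyl]-3-(2-methylpropoxy)cyclohex-2-en-1-one | CC(C)COC1=C(Cc2ccc(OCc3ccccc3)cc2)C(=O)CCC1 | intermediate
5 | 4-(benzyloxy)benzyl bromide | BrCc1ccc(OCc2ccccc2)cc1 | starting material
6 | 2,6-bis[4-(benzyloxy)benzyl]-3-(2-methylpropoxy)cyclohex-2-en-1-one (racemic) | CC(C)COC1=C(Cc2ccc(OCc3ccccc3)cc2)C(=O)C(Cc2ccc(OCc3ccccc3)cc2)CC1 | intermediate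
7 | (4-bromobut-1-yn-1-yl)trimethylsilane | C[Si](C)(C)C#CCCBr | starting material
8 | [4-(trimethylsilyl)but-3-yn-1-yl]magnesium bromide | C[Si](C)(C)C#CCC[Mg]Br | intermediate
9 | 2,6-bis[4-(benzyloxy)benzyl]-3-(2-methylpropoxy)-1-[4-(trimethylsilyl)but-3-yn-1-yl]cyclohex-2-en-1-ol (diastereomer mixture, formed as its metal alkoxide) | CC(C)COC1=C(Cc2ccc(OCc3ccccc3)cc2)C(O)(CCC#C[Si](C)(C)C)C(Cc2ccc(OCc3ccccc3)cc2)CC1 | intermediate
10 | 2,4-bis[4-(benzyloxy)benzyl]-3-[4-(trimethylsilyl)but-3-yn-1-yl]cyclohex-2-en-1-one (racemic) | O=C1CCC(Cc2ccc(OCc3ccccc3)cc2)C(CCC#C[Si](C)(C)C)=C1Cc1ccc(OCc2ccccc2)cc1 | intermediate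
11 | 2,4-bis[4-(benzyloxy)benzyl]-6-(phenylselanyl)-3-[4-(trimethylsilyl)but-3-yn-1-yl]cyclohex-2-en-1-one (diastereomer mixture) | O=C1C([Se]c2ccccc2)CC(Cc2ccc(OCc3ccccc3)cc2)C(CCC#C[Si](C)(C)C)=C1Cc1ccc(OCc2ccccc2)cc1 | intermediate
12 | 2,4-bis[4-(benzyloxy)benzyl]-3-[4-(trimethylsilyl)but-3-yn-1-yl]cyclohexa-2,5-dien-1-one (racemic) | O=C1C=CC(Cc2ccc(OCc3ccccc3)cc2)C(CCC#C[Si](C)(C)C)=C1Cc1ccc(OCc2ccccc2)cc1 | intermediate
13 | 2,4-bis[4-(benzyloxy)benzyl]-3-[4-(trimethylsilyl)but-3-yn-1-yl]phenol | Oc1ccc(Cc2ccc(OCc3ccccc3)cc2)c(CCC#C[Si](C)(C)C)c1Cc1ccc(OCc2ccccc2)cc1 | intermediate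
14 | {4-[3-(benzyloxy)-2,6-bis(4-(benzyloxy)benzyl)phenyl]but-1-yn-1-yl}trimethylsilane | C[Si](C)(C)C#CCCc1c(Cc2ccc(OCc3ccccc3)cc2)ccc(OCc2ccccc2)c1Cc1ccc(OCc2ccccc2)cc1 | intermediate
15 | 1-(benzyloxy)-2,4-bis[4-(benzyloxy)benzyl]-3-(but-3-yn-1-yl)benzene | C#CCCc1c(Cc2ccc(OCc3ccccc3)cc2)ccc(OCc2ccccc2)c1Cc1ccc(OCc2ccccc2)cc1 | intermediate
16 | 3-{2-[3-(benzyloxy)-2,6-bis(4-(benzyloxy)benzyl)phenyl]ethyl}-4,4-dichlorocyclobut-2-en-1-one | O=C1C=C(CCc2c(Cc3ccc(OCc4ccccc4)cc3)ccc(OCc3ccccc3)c2Cc2ccc(OCc3ccccc3)cc2)C1(Cl)Cl | intermediate
17 | 3-{2-[3-(benzyloxy)-2,6-bis(4-(benzyloxy)benzyl)phenyl]ethyl}cyclobut-2-en-1-one | O=C1CC(CCc2c(Cc3ccc(OCc4ccccc4)cc3)ccc(OCc3ccccc3)c2Cc2ccc(OCc3ccccc3)cc2)=C1 | intermediate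
18 | 2-chloro-1,1-dimethoxyethane (chloroacetaldehyde dimethyl acetal) | COC(CCl)OC | starting material
19 | sodium methoxyacetylide | COC#[C-].[Na+] | intermediate
20 | methoxyacetylene (methoxyethyne) | COC#C | intermediate
21 | 3-{2-[3-(benzyloxy)-2,6-bis(4-(benzyloxy)benzyl)phenyl]ethyl}buta-1,3-dien-1-one | O=C=CC(=C)CCc1c(Cc2ccc(OCc3ccccc3)cc2)ccc(OCc2ccccc2)c1Cc1ccc(OCc2ccccc2)cc1 | intermediate
22 | 4-{4-[3-(benzyloxy)-2,6-bis(4-(benzyloxy)benzyl)phenyl]but-1-en-2-yl}-3-methoxycyclobut-2-en-1-one (racemic) | COC1=CC(=O)C1C(=C)CCc1c(Cc2ccc(OCc3ccccc3)cc2)ccc(OCc2ccccc2)c1Cc1ccc(OCc2ccccc2)cc1 | intermediate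
23 | (3E)-5-{2-[3-(benzyloxy)-2,6-bis(4-(benzyloxy)benzyl)phenyl]ethyl}-3-methoxyhexa-1,3,5-trien-1-one | O=C=C/C(OC)=C\C(=C)CCc1c(Cc2ccc(OCc3ccccc3)cc2)ccc(OCc2ccccc2)c1Cc1ccc(OCc2ccccc2)cc1 | intermediate
24 | 5-{2-[3-(benzyloxy)-2,6-bis(4-(benzyloxy)benzyl)phenyl]ethyl}-3-methoxycyclohexa-2,4-dien-1-one | COC1=CC(=O)CC(CCc2c(Cc3ccc(OCc4ccccc4)cc3)ccc(OCc3ccccc3)c2Cc2ccc(OCc3ccccc3)cc2)=C1 | intermediate
25 | 3-{2-[3-(benzyloxy)-2,6-bis(4-(benzyloxy)benzyl)phenyl]ethyl}-5-methoxyphenol | COc1cc(O)cc(CCc2c(Cc3ccc(OCc4ccccc4)cc3)ccc(OCc3ccccc3)c2Cc2ccc(OCc3ccccc3)cc2)c1 | intermediate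
26 | 2,4-bis(4-hydroxybenzyl)-3-[2-(3-hydroxy-5-methoxyphenyl)ethyl]phenol | COc1cc(O)cc(CCc2c(Cc3ccc(O)cc3)ccc(O)c2Cc2ccc(O)cc2)c1 | target

## Step count and risk

Total: 11 steps. Longest linear sequence: 10 steps (steps 1–8, 10, 11); step 9 is a one-step branch.

**Step 10 (key step).** The process most likely to fail is the bimolecular capture of vinylketene 21. Alkyne 20 is low-boiling and thermally fragile, so it may escape or oligomerize before 17 has opened, leaving 21 to dimerize or to acylate the phenol of 25 already formed. A sealed vessel, excess 20 and a brief treatment of the crude product with K2CO3 in MeOH (which would return 25 from any aryl ester) are the first measures. The fallback gives up the benzannulation and forms the bridge by cross-coupling, setting out from 6 and returning at 26.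
- Addition of commercial lithium (trimethylsilyl)acetylide to 6 (THF, −78 to 0 °C) should give 2,6-bis[4-(benzyloxy)benzyl]-3-(2-methylpropoxy)-1-[(trimethylsilyl)ethynyl]cyclohex-2-en-1-ol F1, which 1 M HCl transposes to 2,4-bis[4-(benzyloxy)benzyl]-3-[(trimethylsilyl)ethynyl]cyclohex-2-en-1-one F2.
- Enolate selenenylation as in step 5 gives 2,4-bis[4-(benzyloxy)benzyl]-6-(phenylselanyl)-3-[(trimethylsilyl)ethynyl]cyclohex-2-en-1-one F3. Its oxidation and syn-elimination give 2,4-bis[4-(benzyloxy)benzyl]-3-[(trimethylsilyl)ethynyl]cyclohexa-2,5-dien-1-one F4, which tautomerizes to 2,4-bis[4-(benzyloxy)benzyl]-3-[(trimethylsilyl)ethynyl]phenol F5.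
- K2CO3 in MeOH frees 2,4-bis[4-(benzyloxy)benzyl]-3-ethynylphenol F6.
- Sonogashira coupling of F6 with commercial 3-bromo-5-methoxyphenol (PdCl2(PPh3)2, CuI, Et3N, DMF, 60 °C) gives 2,4-bis[4-(benzyloxy)benzyl]-3-[(3-hydroxy-5-methoxyphenyl)ethynyl]phenol F7.
- Hydrogen over Pd/C then saturates the alkyne and cleaves the two benzyl ethers, giving 26.

This fallback is shorter from 6 than the main route, at the price of buying ring A ready-made instead of building it.

**Step 4.** The carbonyl of 6 is flanked by two benzyl-bearing carbons, so enolization at C6 or β-hydride reduction may outrun 1,2-addition and return 6 or its alcohol. The fallback replaces carbonyl addition by cross-coupling, setting out from 6 and returning at 10.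
- Kinetic enolization and O-triflation (KN(SiMe3)2, PhNTf2, THF, −78 °C) should give 1,3-bis[4-(benzyloxy)benzyl]-4-(2-methylpropoxy)cyclohexa-1,3-dien-2-yl trifluoromethanesulfonate F8.
- Bromide 7 is converted with zinc dust and LiCl in THF into bromo[4-(trimethylsilyl)but-3-yn-1-yl]zinc F9.
- Negishi coupling of F8 with F9 (Pd(OAc)2, 2-dicyclohexylphosphino-2',6'-dimethoxybiphenyl, THF, 50 °C) gives trimethyl{4-[1,3-bis(4-(benzyloxy)benzyl)-4-(2-methylpropoxy)cyclohexa-1,3-dien-2-yl]but-1-yn-1-yl}silane F10.
- Hydrolysis of the dienol ether of F10 with 1 M HCl in THF gives enone 10.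

**Step 5.** The likely failure is oxidative degradation of the electron-rich phenol by peroxide and seleninic by-products once aromatization has occurred. The fallback uses no peroxide and no selenium, setting out from 10 and returning at 13. Kinetic silylation (LiN(iPr)2, Me3SiCl, THF, −78 °C) gives {[3,5-bis(4-(benzyloxy)benzyl)-4-(4-(trimethylsilyl)but-3-yn-1-yl)cyclohexa-1,3-dien-2-yl]oxy}trimethylsilane F11. Saegusa–Ito oxidation of F11 with Pd(OAc)2 in MeCN at rt gives dienone 12, which tautomerizes to 13.

**Step 7.** Dichloroketene may oligomerize faster than it is captured by a bulky, dilute alkyne, and ZnCl2 may cleave benzyl ethers or open the dichlorocyclobutenone during isolation. The fallback is the Ghosez keteniminium cycloaddition, which sets out from 15, bypasses 16 and step 8, and returns at 17. N,N-dimethylacetamide with Tf2O and 2,4,6-collidine in 1,2-dichloroethane generates N,N-dimethylketeniminium trifluoromethanesulfonate F12. At reflux this adds to 15 to give N-(3-{2-[3-(benzyloxy)-2,6-bis(4-(benzyloxy)benzyl)phenyl]ethyl}cyclobut-2-en-1-ylidene)-N-methylmethanaminium trifluoromethanesulfonate F13. Hydrolysis of F13 with aqueous NaHCO3 gives 17.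

## Further compounds

F1 | step 10 | 2,6-bis[4-(benzyloxy)benzyl]-3-(2-methylpropoxy)-1-[(trimethylsilyl)ethynyl]cyclohex-2-en-1-ol | CC(C)COC1=C(Cc2ccc(OCc3ccccc3)cc2)C(O)(C#C[Si](C)(C)C)C(Cc2ccc(OCc3ccccc3)cc2)CC1
F2 | step 10 | 2,4-bis[4-(benzyloxy)benzyl]-3-[(trimethylsilyl)ethynyl]cyclohex-2-en-1-one | O=C1CCC(Cc2ccc(OCc3ccccc3)cc2)C(C#C[Si](C)(C)C)=C1Cc1ccc(OCc2ccccc2)cc1
F3 | step 10 | 2,4-bis[4-(benzyloxy)benzyl]-6-(phenylselanyl)-3-[(trimethylsilyl)ethynyl]cyclohex-2-en-1-one | O=C1C([Se]c2ccccc2)CC(Cc2ccc(OCc3ccccc3)cc2)C(C#C[Si](C)(C)C)=C1Cc1ccc(OCc2ccccc2)cc1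
F4 | step 10 | 2,4-bis[4-(benzyloxy)benzyl]-3-[(trimethylsilyl)ethynyl]cyclohexa-2,5-dien-1-one | O=C1C=CC(Cc2ccc(OCc3ccccc3)cc2)C(C#C[Si](C)(C)C)=C1Cc1ccc(OCc2ccccc2)cc1
F5 | step 10 | 2,4-bis[4-(benzyloxy)benzyl]-3-[(trimethylsilyl)ethynyl]phenol | Oc1ccc(Cc2ccc(OCc3ccccc3)cc2)c(C#C[Si](C)(C)C)c1Cc1ccc(OCc2ccccc2)cc1
F6 | step 10 | 2,4-bis[4-(benzyloxy)benzyl]-3-ethynylphenol | C#Cc1c(Cc2ccc(OCc3ccccc3)cc2)ccc(O)c1Cc1ccc(OCc2ccccc2)cc1
F7 | step 10 | 2,4-bis[4-(benzyloxy)benzyl]-3-[(3-hydroxy-5-methoxyphenyl)ethynyl]phenol | COc1cc(O)cc(C#Cc2c(Cc3ccc(OCc4ccccc4)cc3)ccc(O)c2Cc2ccc(OCc3ccccc3)cc2)c1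
F8 | step 4 | 1,3-bis[4-(benzyloxy)benzyl]-4-(2-methylpropoxy)cyclohexa-1,3-dien-2-yl trifluoromethanesulfonate | CC(C)COC1=C(Cc2ccc(OCc3ccccc3)cc2)C(OS(=O)(=O)C(F)(F)F)=C(Cc2ccc(OCc3ccccc3)cc2)CC1
F9 | step 4 | bromo[4-(trimethylsilyl)but-3-yn-1-yl]zinc | C[Si](C)(C)C#CCC[Zn]Br
F10 | step 4 | trimethyl{4-[1,3-bis(4-(benzyloxy)benzyl)-4-(2-methylpropoxy)cyclohexa-1,3-dien-2-yl]but-1-yn-1-yl}silane | CC(C)COC1=C(Cc2ccc(OCc3ccccc3)cc2)C(CCC#C[Si](C)(C)C)=C(Cc2ccc(OCc3ccccc3)cc2)CC1
F11 | step 5 | {[3,5-bis(4-(benzyloxy)benzyl)-4-(4-(trimethylsilyl)but-3-yn-1-yl)cyclohexa-1,3-dien-2-yl]oxy}trimethylsilane | C[Si](C)(C)OC1=CCC(Cc2ccc(OCc3ccccc3)cc2)C(CCC#C[Si](C)(C)C)=C1Cc1ccc(OCc2ccccc2)cc1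
F12 | step 7 | N,N-dimethylketeniminium trifluoromethanesulfonate | C=C=[N+](C)C.[O-]S(=O)(=O)C(F)(F)F
F13 | step 7 | N-(3-{2-[3-(benzyloxy)-2,6-bis(4-(benzyloxy)benzyl)phenyl]ethyl}cyclobut-2-en-1-ylidene)-N-methylmethanaminium trifluoromethanesulfonate | C[N+](C)=C1CC(CCc2c(Cc3ccc(OCc4ccccc4)cc3)ccc(OCc3ccccc3)c2Cc2ccc(OCc3ccccc3)cc2)=C1.[O-]S(=O)(=O)C(F)(F)F
A1 | alternative 1 | 2,4-bis[4-(benzyloxy)benzyl]-3-bromophenyl pivalate | CC(C)(C)C(=O)Oc1ccc(Cc2ccc(OCc3ccccc3)cc2)c(Br)c1Cc1ccc(OCc2ccccc2)cc1
A2 | alternative 1 | 3-bromo-2,4-bis(bromomethyl)phenyl pivalate | CC(C)(C)C(=O)Oc1ccc(CBr)c(Br)c1CBr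
A3 | alternative 1 | 4-(benzyloxy)phenylboronic acid | OB(O)c1ccc(OCc2ccccc2)cc1
A4 | alternative 2 | 2-{2-[3-(benzyloxy)-5-methoxyphenyl]-1-[3-(benzyloxy)-2,6-bis(4-(benzyloxy)benzyl)phenyl]ethyl}-4,4,5,5-tetramethyl-1,3,2-dioxaborolane (racemic) | COc1cc(OCc2ccccc2)cc(CC(B2OC(C)(C)C(C)(C)O2)c2c(Cc3ccc(OCc4ccccc4)cc3)ccc(OCc3ccccc3)c2Cc2ccc(OCc3ccccc3)cc2)c1
A5 | alternative 2 | 2-[3-(benzyloxy)-2,6-bis(4-(benzyloxy)benzyl)phenyl]-4,4,5,5-tetramethyl-1,3,2-dioxaborolane | CC1(C)OB(OC1(C)C)c1c(Cc2ccc(OCc3ccccc3)cc2)ccc(OCc2ccccc2)c1Cc1ccc(OCc2ccccc2)cc1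
A6 | alternative 2 | 3-(benzyloxy)-5-methoxyphenyl trifluoromethanesulfonate | COc1cc(OCc2ccccc2)cc(OS(=O)(=O)C(F)(F)F)c1
A7 | alternative 2 | vinyllithium | [Li]C=C
A8 | alternative 3 | {4-(benzyloxy)-2-[2-(3-(benzyloxy)-5-methoxyphenyl)ethyl]-1,3-phenylene}bis{[4-(benzyloxy)phenyl]methanone} | COc1cc(CCc2c(C(=O)c3ccc(OCc4ccccc4)cc3)ccc(OCc3ccccc3)c2C(=O)c2ccc(OCc3ccccc3)cc2)cc(OCc2ccccc2)c1
A9 | alternative 3 | 1-(benzyloxy)-3-{2-[3-(benzyloxy)-2,6-dibromophenyl]ethyl}-5-methoxybenzene | COc1cc(CCc2c(Br)ccc(OCc3ccccc3)c2Br)cc(OCc2ccccc2)c1
A10 | alternative 3 | carbon monoxide | [C-]#[O+]
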